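**Strategy.** The ten-membered carbocycle (C1–C10) is closed last, by ring-closing metathesis that forms the trisubstituted C4=C5 alkene between the C3 benzoate carbon and the lactone carbon C6; the ring itself enforces the 4Z geometry (cis-cyclodecene). Everything else is set before on an open chain, because the 3β and 8β oxygens point into the ring, where ring-forming carbonyl additions would not place them. The precursor is a seco-triene: a trans-α-methylene-γ-butyrolactone carrying a C6 propenyl group (zinc Barbier reaction of a resolved bromomethylbutenolide, C8 inverted by Mitsunobu esterification) and a chain with the Shi epoxide, the C3 benzoate and a C4 isopropenyl terminus.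

Key step: step 17

Remark: locants C1–C15 follow germacranolide numbering of the target (ring C1–C10, lactone carbonyl C12, methylene C13, methyls C14 on C10 and C15 on C4); compounds 1, 5, 6, 9, 12, 13, 18 and 21 are taken as commercial.

**Epoxy acid**

Step 1
Reactants: 1 methyl angelate [methyl (Z)-2-methylbut-2-enoate]
Product: 2 (Z)-2-methylbut-2-en-1-ol
Conditions: iBu2AlH (2.2 equiv), CH2Cl2, −78 °C to 0 °C
Reagents that add atoms: none
Why: 1,2-reduction of the enoate by the aluminium hydride (DIBAL reduction) should leave the Z alkene untouched.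

Step 2
Reactants: 2 (Z)-2-methylbut-2-en-1-ol
Product: 3 [(2S,3R)-2,3-dimethyloxiran-2-yl]methanol
Conditions: Ti(OiPr)4 (10 mol%), L-(+)-diethyl tartrate (12 mol%), t-BuOOH, 4 Å molecular sieves, CH2Cl2, −20 °C
Reagents that add atoms: tert-butyl hydroperoxide CC(C)(C)OO
Why: Sharpless asymmetric epoxidation, in which the L-(+)-tartrate titanium complex delivers oxygen to the face that gives the 2S centre (as with nerol) and cis addition to the Z alkene fixes C3 as R.

Step 3
Reactants: 3 [(2S,3R)-2,3-dimethyloxiran-2-yl]methanol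
Product: 4 (2R,3R)-2,3-dimethyloxirane-2-carboxylic acid (epoxyangelic acid)
Conditions: RuCl3 (2 mol%), NaIO4 (3 equiv), CCl4/MeCN/H2O, 23 °C
Reagents that add atoms: sodium periodate [Na+].[O-]I(=O)(=O)=O; water O
Why: catalytic RuO4 oxidation takes the primary alcohol to the acid without touching the two epoxide stereocentres (the C2 descriptor changes by priority only).

**Butenolide**

Step 4
Reactants: 5 crotonaldehyde [(E)-but-2-enal]; 6 vinylmagnesium bromide
Product: 7 rac-(E)-hexa-1,4-dien-3-ol
Conditions: THF, −78 °C to 0 °C; aqueous NH4Cl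
Reagents that add atoms: none
Why: Grignard 1,2-addition to the enal should give the racemic bis-allylic carbinol.

Step 5
Reactants: 7 rac-(E)-hexa-1,4-dien-3-ol
Product: 8 (S,E)-hexa-1,4-dien-3-ol
Conditions: Ti(OiPr)4 (1.0 equiv), D-(−)-diisopropyl tartrate (1.2 equiv), t-BuOOH (0.6 equiv), 4 Å molecular sieves, CH2Cl2, −20 °C, stopped beyond half conversion
Reagents that add atoms: none
Why: Sharpless kinetic resolution, in which the D-(−)-tartrate catalyst epoxidises the R enantiomer quickly at its E-propenyl group while the S enantiomer, matched only at its slow vinyl group, should be recovered.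

Step 6
Reactants: 8 (S,E)-hexa-1,4-dien-3-ol; 9 2-(bromomethyl)acrylic acid
Product: 10 (S,E)-hexa-1,4-dien-3-yl 2-(bromomethyl)acrylate
Conditions: N,N'-dicyclohexylcarbodiimide, 4-(dimethylamino)pyridine (5 mol%), CH2Cl2, 0 °C
Reagents that add atoms: none
Why: Steglich esterification acylates the carbinol oxygen and does not touch the stereocentre.

Step 7
Reactants: 10 (S,E)-hexa-1,4-dien-3-yl 2-(bromomethyl)acrylate
Product: 11 (R)-3-(bromomethyl)-5-[(E)-prop-1-en-1-yl]furan-2(5H)-one
Conditions: second-generation Grubbs catalyst (5 mol%), CH2Cl2 (0.01 M), 40 °C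
Reagents that add atoms: none
Why: ring-closing metathesis, in which the carbene loads on the terminal vinyl group and closes onto the acrylate, so that the propenyl group is the one left on C6 (the descriptor becomes R by priority only).

**Epoxy aldehyde**

Step 8
Reactants: 12 tert-butyl(but-3-yn-1-yloxy)dimethylsilane; 13 ethylene oxide
Product: 16 (E)-6-[(tert-butyldimethylsilyl)oxy]-4-methylhex-3-en-1-ol, via alkenyldimethylalane 14 (not isolated), via lithium alkenylalanate 15 (not isolated)
Conditions: Me3Al (2 equiv), Cp2ZrCl2 (0.25 equiv), CH2Cl2, 23 °C; then n-BuLi, hexane/THF, −78 °C; then 13, −30 °C to 23 °C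
Reagents that add atoms: trimethylaluminium C[Al](C)C
Why: Negishi zirconium-catalysed carboalumination adds methyl and aluminium syn across the alkyne (E-trisubstituted alkene C1=C10), and the derived alanate opens ethylene oxide at carbon.

Step 9
Reactants: 16 (E)-6-[(tert-butyldimethylsilyl)oxy]-4-methylhex-3-en-1-ol
Product: 17 (E)-6-[(tert-butyldimethylsilyl)oxy]-4-methylhex-3-enal
Conditions: Dess–Martin periodinane, NaHCO3, CH2Cl2, 0 °C; used crude
Reagents that add atoms: none
Why: buffered Dess–Martin oxidation should give the β,γ-unsaturated aldehyde without moving the alkene into conjugation.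

Step 10
Reactants: 17 (E)-6-[(tert-butyldimethylsilyl)oxy]-4-methylhex-3-enal; 18 2-bromopropene
Product: 20 (3S,5E)-8-[(tert-butyldimethylsilyl)oxy]-2,6-dimethylocta-1,5-dien-3-ol, via isopropenylchromium dichloride 19 (not isolated)
Conditions: CrCl2 (4 equiv), NiCl2 (2 mol%), N-[2-(4-isopropyl-4,5-dihydrooxazol-2-yl)-6-methylphenyl]methanesulfonamide (single enantiomer, the one that delivers 3S; 4.4 equiv), Et3N, THF, 23 °C
Reagents that add atoms: none
Why: asymmetric Nozaki–Hiyama–Kishi alkenylation, in which the chiral sulfonamide on the trivalent chromium alkenyl differentiates the aldehyde faces and sets C3 (S) while the neutral medium spares the β,γ-alkene.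

Step 11
Reactants: 20 (3S,5E)-8-[(tert-butyldimethylsilyl)oxy]-2,6-dimethylocta-1,5-dien-3-ol; 21 benzoyl chloride
Product: 22 (3S,5E)-8-[(tert-butyldimethylsilyl)oxy]-2,6-dimethylocta-1,5-dien-3-yl benzoate
Conditions: pyridine, 4-(dimethylamino)pyridine (10 mol%), CH2Cl2, 0 °C to 23 °C
Reagents that add atoms: none
Why: acylation of the secondary allylic alcohol installs the C3 benzoate of the target with retention.

Step 12
Reactants: 22 (3S,5E)-8-[(tert-butyldimethylsilyl)oxy]-2,6-dimethylocta-1,5-dien-3-yl benzoate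
Product: 23 (S)-1-[(2R,3R)-3-{2-[(tert-butyldimethylsilyl)oxy]ethyl}-3-methyloxiran-2-yl]-3-methylbut-3-en-2-yl benzoate
Conditions: Shi ketone (1,2:4,5-di-O-isopropylidene-β-D-erythro-2,3-hexodiulo-2,6-pyranose, 30 mol%), KHSO5 (as Oxone), K2CO3, Bu4NHSO4, MeCN/dimethoxymethane/aqueous Na2B4O7 buffer (pH 10.5), 0 °C
Reagents that add atoms: potassium peroxymonosulfate [K+].[O-]S(=O)(=O)OO
Why: Shi epoxidation, in which the chiral dioxirane attacks the electron-rich E-trisubstituted alkene through the spiro transition state and should give the (R,R)-epoxide (C1, C10) under catalyst control, the 1,1-disubstituted alkene beside the benzoate being left.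

Step 13
Reactants: 23 silyl ether above
Product: 24 (S)-1-[(2R,3R)-3-(2-hydroxyethyl)-3-methyloxiran-2-yl]-3-methylbut-3-en-2-yl benzoate
Conditions: Bu4NF, AcOH (1:1), THF, 0 °C to 23 °C
Reagents that add atoms: none
Why: buffered fluoride desilylation frees the primary alcohol without opening the epoxide or moving the benzoate.

Step 14
Reactants: 24 primary alcohol above
Product: 25 (S)-3-methyl-1-[(2R,3R)-3-methyl-3-(2-oxoethyl)oxiran-2-yl]but-3-en-2-yl benzoate
Conditions: Dess–Martin periodinane, NaHCO3, CH2Cl2, 0 °C; used crude at once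
Reagents that add atoms: none
Why: buffered Dess–Martin oxidation gives the β,γ-epoxy aldehyde without the base that would open the epoxide by elimination.

**Coupling and ring closure**

Step 15
Reactants: 11 (R)-3-(bromomethyl)-5-[(E)-prop-1-en-1-yl]furan-2(5H)-one; 25 epoxy aldehyde above
Product: 27 (S)-1-{(2R,3R)-3-[(S)-2-hydroxy-2-{(2R,3R)-4-methylidene-5-oxo-2-[(E)-prop-1-en-1-yl]oxolan-3-yl}ethyl]-3-methyloxiran-2-yl}-3-methylbut-3-en-2-yl benzoate (C6 R, C7 R, C8 S), via allylzinc bromide 26 (not isolated)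
Conditions: Zn dust, THF/saturated aqueous NH4Cl (2:1), 0 °C to 23 °C
Reagents that add atoms: none
Why: zinc Barbier allylation of the α-(bromomethyl)butenolide, in which the allylzinc reacts at C7 through a chair transition state on the face anti to the C6 propenyl group (trans lactone, C7 R) with the aldehyde chain equatorial, which should give the anti 8S carbinol and unveil the α-methylene lactone.

Step 16
Reactants: 27 Barbier adduct above; 4 (2R,3R)-2,3-dimethyloxirane-2-carboxylic acid
Product: 28 (R)-2-{(2R,3R)-3-[(S)-2-(benzoyloxy)-3-methylbut-3-en-1-yl]-2-methyloxiran-2-yl}-1-{(2R,3R)-4-methylidene-5-oxo-2-[(E)-prop-1-en-1-yl]oxolan-3-yl}ethyl (2R,3R)-2,3-dimethyloxirane-2-carboxylate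
Conditions: PPh3, diisopropyl azodicarboxylate, toluene, −20 °C to 23 °C
Reagents that add atoms: none
Why: Mitsunobu esterification, in which the carboxylate displaces the C8 oxyphosphonium group by SN2 with inversion (8S to 8R), so that the ester and the required C8 configuration arrive together.

Step 17
Reactants: 28 seco-triene above
Product: 29 target, (1R,3S,4Z,6R,7R,8R,10R)-3-benzoyloxy-1,10-epoxy-8-[(2R,3R)-2,3-dimethyloxirane-2-carbonyloxy]germacra-4,11(13)-dien-12,6-olide (CNP0324463.6)
Conditions: second-generation Hoveyda–Grubbs catalyst (15 mol%), 1,4-benzoquinone (30 mol%), toluene (0.001 M), 80 °C, argon sparge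
Reagents that add atoms: none
Why: Olefin metathesis by the Chauvin mechanism: the ruthenium carbene exchanges onto the C5 propenyl terminus, adds across the C4 isopropenyl group to a ruthenacyclobutane and releases the ring alkene and propene, the closest known reaction type being ring-closing metathesis to ten-membered carbocycles with a trisubstituted alkene. The ten-membered ring C1–C10 is closed by intramolecular alkene metathesis across C4=C5 (macrocyclic mode, made irreversible by sparging out propene). No stereocentre is formed; the one new stereoelement, the C4=C5 geometry, is controlled by the ring, since a ten-membered ring accommodates the cis (4Z) alkene and the E isomer would be a strained trans-cyclodecene. The step needs ring closure to beat oligomerisation, which high dilution and the turn imposed by the trans-lactone and the trans-epoxide should secure. It also needs chemoselectivity, which the substrate secures because the electron-poor 1,1-disubstituted C11=C13 alkene, the epoxides and the esters are inert to the carbene; benzoquinone suppresses alkene migration by ruthenium hydrides.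

**Compound list**

1 | methyl angelate [methyl (Z)-2-methylbut-2-enoate] | C/C=C(/C)C(=O)OC | starting material
2 | (Z)-2-methylbut-2-en-1-ol | C/C=C(/C)CO | intermediate
3 | [(2S,3R)-2,3-dimethyloxiran-2-yl]methanol | OC[C@]1(C)O[C@@H]1C | intermediate
4 | (2R,3R)-2,3-dimethyloxirane-2-carboxylic acid | OC(=O)[C@]1(C)O[C@@H]1C | intermediate
5 | crotonaldehyde [(E)-but-2-enal] | C/C=C/C=O | starting material
6 | vinylmagnesium bromide | C=C[Mg]Br | starting material
7 | rac-(E)-hexa-1,4-dien-3-ol | C=CC(O)/C=C/C | intermediate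
8 | (S,E)-hexa-1,4-dien-3-ol | C=C[C@H](O)/C=C/C | intermediate
9 | 2-(bromomethyl)acrylic acid | C=C(CBr)C(=O)O | starting material
10 | (S,E)-hexa-1,4-dien-3-yl 2-(bromomethyl)acrylate | C=C(CBr)C(=O)O[C@@H](C=C)/C=C/C | intermediate
11 | (R)-3-(bromomethyl)-5-[(E)-prop-1-en-1-yl]furan-2(5H)-one | O=C1O[C@H](/C=C/C)C=C1CBr | intermediate
12 | tert-butyl(but-3-yn-1-yloxy)dimethylsilane | C#CCCO[Si](C)(C)C(C)(C)C | starting material
13 | ethylene oxide | C1CO1 | starting material
14 | [(E)-4-(tert-butyldimethylsilyloxy)-2-methylbut-1-en-1-yl]dimethylalane (not isolated) | C[Al](C)/C=C(\C)CCO[Si](C)(C)C(C)(C)C | intermediate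
15 | lithium butyl[(E)-4-(tert-butyldimethylsilyloxy)-2-methylbut-1-en-1-yl]dimethylalanate (not isolated) | [Li+].CCCC[Al-](C)(C)/C=C(\C)CCO[Si](C)(C)C(C)(C)C | intermediate
16 | (E)-6-[(tert-butyldimethylsilyl)oxy]-4-methylhex-3-en-1-ol | OCC/C=C(\C)CCO[Si](C)(C)C(C)(C)C | intermediate
17 | (E)-6-[(tert-butyldimethylsilyl)oxy]-4-methylhex-3-enal | O=CC/C=C(\C)CCO[Si](C)(C)C(C)(C)C | intermediate
18 | 2-bromopropene | C=C(C)Br | starting material
19 | isopropenylchromium dichloride (not isolated) | C=C(C)[Cr](Cl)Cl | intermediate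
20 | (3S,5E)-8-[(tert-butyldimethylsilyl)oxy]-2,6-dimethylocta-1,5-dien-3-ol | C=C(C)[C@@H](O)C/C=C(\C)CCO[Si](C)(C)C(C)(C)C | intermediate
21 | benzoyl chloride | O=C(Cl)c1ccccc1 | starting material
22 | (3S,5E)-8-[(tert-butyldimethylsilyl)oxy]-2,6-dimethylocta-1,5-dien-3-yl benzoate | C=C(C)[C@@H](OC(=O)c1ccccc1)C/C=C(\C)CCO[Si](C)(C)C(C)(C)C | intermediate
23 | (S)-1-[(2R,3R)-3-{2-[(tert-butyldimethylsilyl)oxy]ethyl}-3-methyloxiran-2-yl]-3-methylbut-3-en-2-yl benzoate | C=C(C)[C@@H](OC(=O)c1ccccc1)C[C@H]1O[C@]1(C)CCO[Si](C)(C)C(C)(C)C | intermediate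
24 | (S)-1-[(2R,3R)-3-(2-hydroxyethyl)-3-methyloxiran-2-yl]-3-methylbut-3-en-2-yl benzoate | C=C(C)[C@@H](OC(=O)c1ccccc1)C[C@H]1O[C@]1(C)CCO | intermediate
25 | (S)-3-methyl-1-[(2R,3R)-3-methyl-3-(2-oxoethyl)oxiran-2-yl]but-3-en-2-yl benzoate | C=C(C)[C@@H](OC(=O)c1ccccc1)C[C@H]1O[C@]1(C)CC=O | intermediate
26 | bromo{[(R)-2-oxo-5-((E)-prop-1-en-1-yl)-2,5-dihydrofuran-3-yl]methyl}zinc (not isolated) | Br[Zn]CC1=C[C@@H](/C=C/C)OC1=O | intermediate
27 | Barbier adduct, 8S alcohol (C1 R, C3 S, C6 R, C7 R, C8 S, C10 R), name as in step 15 | C=C1C(=O)O[C@H](/C=C/C)[C@H]1[C@@H](O)C[C@@]1(C)O[C@@H]1C[C@H](OC(=O)c1ccccc1)C(C)=C | intermediate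
28 | seco-triene, 8R epoxyangelate (C1 R, C3 S, C6 R, C7 R, C8 R, C10 R), name as in step 16 | C=C1C(=O)O[C@H](/C=C/C)[C@H]1[C@H](OC(=O)[C@]2(C)O[C@@H]2C)C[C@@]2(C)O[C@@H]2C[C@H](OC(=O)c2ccccc2)C(C)=C | intermediate
29 | target, name as in step 17 | C=C1C(=O)O[C@@H]2/C=C(/C)[C@@H](OC(=O)c3ccccc3)C[C@H]3O[C@]3(C)C[C@@H](OC(=O)[C@]3(C)O[C@@H]3C)[C@@H]12 | target

**Count.** Total steps: 17. Longest linear sequence: 10 steps (steps 8 to 17).

**Steps most likely to fail**

1. Step 17 (ring-closing metathesis). Ring closure onto the hindered 1,1-disubstituted alkene beside the benzoate may be outrun by intermolecular metathesis, so that oligomers form instead of the ring. The fallback closes the ring at C3–C4 by an intramolecular Nozaki–Hiyama–Kishi reaction on a Z-alkenyl iodide. It sets out from alcohol 16 (with acids 9 and 4) and comes back to the route at 29.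
 - Aldehyde half: alcohol 16 is protected (NaH, 4-methoxybenzyl chloride) as the PMB ether F1, epoxidised as in step 12 to the (R,R)-epoxide F2, desilylated (Bu4NF, AcOH) to the alcohol F3 and oxidised (Dess–Martin periodinane) to the epoxy aldehyde F4.
 - Iodobutenolide half: acrolein and propynylmagnesium bromide give the racemic enynol F5, which is resolved (Ti(OiPr)4, L-(+)-diisopropyl tartrate, t-BuOOH) to the S enynol F6. Trans-hydroalumination and iodination (NaAlH2(OCH2CH2OMe)2, then I2) give the Z-iododienol F7; esterification with 9 gives the acrylate F8, and ring-closing metathesis as in step 7 gives the iodobutenolide F9.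
 - Union and closure: zinc Barbier reaction of F9 with F4 gives the 8S alcohol F10, and Mitsunobu esterification with 4 gives the 8R ester F11. Removal of the PMB group (DDQ, buffered CH2Cl2) gives the alcohol F12, and Dess–Martin oxidation gives the aldehyde F13. CrCl2 with catalytic NiCl2 in DMSO at high dilution closes the ring to the allylic alcohol F14. Benzoylation (benzoyl chloride for the 3S epimer, Mitsunobu reaction with benzoic acid for a 3R epimer) gives 29.

2. Step 16 (Mitsunobu esterification). The activated C8 oxyphosphonium may eliminate toward the acidic C7–H, or displacement at the doubly flanked carbinol may not occur. The fallback sets out from 27 and comes back at 28: Dess–Martin oxidation gives the C8 ketone F15, reagent-controlled reduction [(S)-1-methyl-3,3-diphenyl-tetrahydropyrrolo[1,2-c][1,3,2]oxazaborole, catecholborane, toluene, −78 °C] should give the 8R alcohol F16, and Yamaguchi esterification with 4 (2,4,6-trichlorobenzoyl chloride, Et3N, then 4-(dimethylamino)pyridine) gives 28.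

3. Step 10 (asymmetric Nozaki–Hiyama–Kishi alkenylation). Facial discrimination by the chiral ligand may be insufficient, which would carry C3 epimers forward. The fallback sets out from 17 and comes back at 20: isopropenylmagnesium bromide gives the racemic alcohol F17, Dess–Martin oxidation gives the enone F18, and reduction with the (R)-enantiomer of the oxazaborolidine above and catecholborane should give 20.

**Further compounds**

F1 | step 17 | (E)-tert-butyl{[6-(4-methoxybenzyloxy)-3-methylhex-3-en-1-yl]oxy}dimethylsilane | COc1ccc(COCC/C=C(\C)CCO[Si](C)(C)C(C)(C)C)cc1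
F2 | step 17 | tert-butyl(2-{(2R,3R)-3-[2-(4-methoxybenzyloxy)ethyl]-2-methyloxiran-2-yl}ethoxy)dimethylsilane | COc1ccc(COCC[C@H]2O[C@]2(C)CCO[Si](C)(C)C(C)(C)C)cc1
F3 | step 17 | 2-{(2R,3R)-3-[2-(4-methoxybenzyloxy)ethyl]-2-methyloxiran-2-yl}ethan-1-ol | COc1ccc(COCC[C@H]2O[C@]2(C)CCO)cc1
F4 | step 17 | 2-{(2R,3R)-3-[2-(4-methoxybenzyloxy)ethyl]-2-methyloxiran-2-yl}acetaldehyde | COc1ccc(COCC[C@H]2O[C@]2(C)CC=O)cc1
F5 | step 17 | rac-hex-1-en-4-yn-3-ol | C=CC(O)C#CC
F6 | step 17 | (S)-hex-1-en-4-yn-3-ol | C=C[C@H](O)C#CC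
F7 | step 17 | (S,Z)-5-iodohexa-1,4-dien-3-ol | C=C[C@H](O)/C=C(/C)I
F8 | step 17 | (S,Z)-5-iodohexa-1,4-dien-3-yl 2-(bromomethyl)acrylate | C=C(CBr)C(=O)O[C@@H](C=C)/C=C(/C)I
F9 | step 17 | (S)-3-(bromomethyl)-5-[(Z)-2-iodoprop-1-en-1-yl]furan-2(5H)-one | O=C1O[C@H](/C=C(/C)I)C=C1CBr
F10 | step 17 | Barbier adduct of F9 and F4, 8S alcohol (configured as 27 at C1, C6, C7, C8, C10) | C=C1C(=O)O[C@H](/C=C(/C)I)[C@H]1[C@@H](O)C[C@@]1(C)O[C@@H]1CCOCc1ccc(OC)cc1
F11 | step 17 | 8R (2R,3R)-2,3-dimethyloxirane-2-carboxylate of F10 (inverted at C8) | C=C1C(=O)O[C@H](/C=C(/C)I)[C@H]1[C@H](OC(=O)[C@]2(C)O[C@@H]2C)C[C@@]2(C)O[C@@H]2CCOCc2ccc(OC)cc2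
F12 | step 17 | primary C3 alcohol from F11 | C=C1C(=O)O[C@H](/C=C(/C)I)[C@H]1[C@H](OC(=O)[C@]2(C)O[C@@H]2C)C[C@@]2(C)O[C@@H]2CCO
F13 | step 17 | C3 aldehyde from F12 | C=C1C(=O)O[C@H](/C=C(/C)I)[C@H]1[C@H](OC(=O)[C@]2(C)O[C@@H]2C)C[C@@]2(C)O[C@@H]2CC=O
F14 | step 17 | 3-O-debenzoyl target, (3S)-allylic alcohol | C=C1C(=O)O[C@@H]2/C=C(/C)[C@@H](O)C[C@H]3O[C@]3(C)C[C@@H](OC(=O)[C@]3(C)O[C@@H]3C)[C@@H]12
F15 | step 16 | C8 ketone from 27 | C=C1C(=O)O[C@H](/C=C/C)[C@H]1C(=O)C[C@@]1(C)O[C@@H]1C[C@H](OC(=O)c1ccccc1)C(C)=C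
F16 | step 16 | 8R alcohol (C8 epimer of 27) | C=C1C(=O)O[C@H](/C=C/C)[C@H]1[C@H](O)C[C@@]1(C)O[C@@H]1C[C@H](OC(=O)c1ccccc1)C(C)=C
F17 | step 10 | rac-(E)-8-[(tert-butyldimethylsilyl)oxy]-2,6-dimethylocta-1,5-dien-3-ol | C=C(C)C(O)C/C=C(\C)CCO[Si](C)(C)C(C)(C)C
F18 | step 10 | (E)-8-[(tert-butyldimethylsilyl)oxy]-2,6-dimethylocta-1,5-dien-3-one | C=C(C)C(=O)C/C=C(\C)CCO[Si](C)(C)C(C)(C)C
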